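**Retrosynthetic overview**

1. The target arises from a protected precursor by hydrogenolysis, which removes four benzyl groups and one helper chlorine (C6' of ring B). That precursor comes from DDQ oxidation of a 4-silyloxy-2H-chromene to the second 4-pyranone ring.
2. Key disconnection: both bonds at ring B, C1'–C2 (to the chromone) and C2'–C8'' (to the apigenin unit), are made in one pot on 3-chloro-5-methoxybenzyne. 8-Magnesiated tri-O-benzylapigenin adds to the aryne, and the biaryl Grignard reagent so formed attacks C2 of the 4-silyloxybenzopyrylium salt of 5-benzyloxy-7-methoxychromone.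
3. Enabling feature: in ring B (the central anisole ring; C1' carries chromone C2, C2' carries apigenin C8'', C4' carries OMe) the two large units sit on adjacent carbons, which are the two ends of an aryne triple bond. The free CH at C6', beside C1', can hold a chlorine that fixes which end takes the nucleophile.
4. Ring order: the three apigenin rings are bought intact (apigenin, then benzylation and C8 iodination). Ring B comes from 2-chloro-4-methoxyphenol as an iodo triflate. The pyranone of the chromone is closed from an acetophenone by the enaminone route before the key step and is re-aromatised after it.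

Key step: step 7

Assumption: the target is drawn without stereodescriptors, so the hindered C2'–C8'' biaryl axis is treated as unspecified and no step controls it.

**Route**

Step 1
Reactants: 1 apigenin
Product: 2 5,7-bis(benzyloxy)-2-[4-(benzyloxy)phenyl]-4H-chromen-4-one
Conditions: BnBr (excess), K2CO3, Bu4NI (cat.), DMF, 80 °C
Reagents that add atoms: benzyl bromide, BrCc1ccccc1
Why: Williamson ether synthesis; excess benzyl bromide and heat in DMF should also alkylate the hydrogen-bonded 5-OH.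

Step 2
Reactants: 2 5,7-bis(benzyloxy)-2-[4-(benzyloxy)phenyl]-4H-chromen-4-one
Product: 3 5,7-bis(benzyloxy)-2-[4-(benzyloxy)phenyl]-8-iodo-4H-chromen-4-one
Conditions: NIS, TFA (cat.), MeCN/CH2Cl2, 0 °C → rt
Reagents that add atoms: N-iodosuccinimide, O=C1CCC(=O)N1I
Why: Electrophilic aromatic iodination; C8 of ring A is activated by the 7- and 5-benzyloxy groups and the ring oxygen and is less hindered than C6, which lies between two benzyloxy groups, as is usual for 5,7-di-O-alkylflavones.

Step 3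
Reactants: 4 2-chloro-4-methoxyphenol
Product: 5 2-chloro-6-iodo-4-methoxyphenol
Conditions: NIS, TsOH (cat.), MeCN, rt
Reagents that add atoms: N-iodosuccinimide, O=C1CCC(=O)N1I
Why: Electrophilic aromatic iodination directed ortho to the phenol OH; the para position is blocked by OMe and C6 is the only free ortho site.

Step 4
Reactants: 5 2-chloro-6-iodo-4-methoxyphenol
Product: 6 2-chloro-6-iodo-4-methoxyphenyl trifluoromethanesulfonate
Conditions: Tf2O, pyridine, CH2Cl2, 0 °C
Reagents that add atoms: trifluoromethanesulfonic anhydride, O=S(=O)(OS(=O)(=O)C(F)(F)F)C(F)(F)F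
Why: O-Sulfonylation of a phenol gives the ortho-iodoaryl triflate, a standard aryne precursor.

Step 5
Reactants: 7 1-(2,6-dihydroxy-4-methoxyphenyl)ethanone
Product: 8 1-[2-(benzyloxy)-6-hydroxy-4-methoxyphenyl]ethanone
Conditions: BnBr (1.05 equiv), K2CO3, acetone, reflux
Reagents that add atoms: benzyl bromide, BrCc1ccccc1
Why: Williamson mono-etherification of a symmetrical diol; after the first alkylation the remaining OH is held in a hydrogen bond to the ketone and should react much more slowly.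

Step 6
Reactants: 8 1-[2-(benzyloxy)-6-hydroxy-4-methoxyphenyl]ethanone
Product: 10 5-(benzyloxy)-7-methoxy-4H-chromen-4-one, via enaminone 9 (not isolated)
Conditions: DMF-DMA, toluene, 100 °C; then HCl (aq), CH2Cl2, 40 °C
Reagents that add atoms: N,N-dimethylformamide dimethyl acetal, COC(OC)N(C)C
Why: Condensation of the methyl ketone with the amide acetal gives the enaminone, and acid then promotes 6-endo oxa-Michael addition of the phenol with loss of dimethylamine (the enaminone chromone synthesis).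

Step 7
Reactants: 3 5,7-bis(benzyloxy)-2-[4-(benzyloxy)phenyl]-8-iodo-4H-chromen-4-one; 6 2-chloro-6-iodo-4-methoxyphenyl trifluoromethanesulfonate; 10 5-(benzyloxy)-7-methoxy-4H-chromen-4-one
Product: 15 8-{2-[5-(benzyloxy)-4-(tert-butyldimethylsilyloxy)-7-methoxy-2H-chromen-2-yl]-3-chloro-5-methoxyphenyl}-5,7-bis(benzyloxy)-2-[4-(benzyloxy)phenyl]-4H-chromen-4-one (racemic), via flavon-8-ylmagnesium chloride 11 (not isolated), via 3-chloro-5-methoxybenzyne 12 (not isolated), via biarylmagnesium chloride 13 (not isolated), via 4-silyloxybenzopyrylium triflate 14 (not isolated)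
Conditions: 3, iPrMgCl·LiCl, THF, −30 °C; then 6 and Me3SiCH2MgCl (slow addition), −78 °C; then 14 (made apart from 10, TBSOTf, CH2Cl2, 40 °C) by cannula, −78 → −30 °C; aq NaHCO3
Reagents that add atoms: tert-butyldimethylsilyl trifluoromethanesulfonate, CC(C)(C)[Si](C)(C)OS(=O)(=O)C(F)(F)F
Why: Iodine–magnesium exchange turns 3 into Grignard reagent 11; Me3SiCH2MgCl then exchanges the iodide of 6, the ortho-magnesiated triflate loses Mg(OTf)Cl to give aryne 12, 11 adds to it to give biaryl Grignard reagent 13, and 13 attacks C2 of benzopyrylium salt 14. The closest known reaction types are the addition of aryl Grignard reagents to 3-haloarynes followed by electrophile capture (as in the two-aryne terphenyl synthesis and in biaryl phosphine syntheses) and the addition of organometallic reagents to C2 of 4-silyloxybenzopyrylium salts made from chromones and silyl triflates. No ring is closed. The only new stereocentre, C2 of the 2H-chromene, forms without control (racemic, mixed with respect to the biaryl axis) and is erased in step 8. The step needs one regiochemistry on the aryne, and the chlorine beside the triple bond secures it: its inductive pull and the distortion it causes place the carbanion on C1' next to chlorine and send the bulky nucleophile to the remote C2', while the para methoxy group has only a weak say. Attack at C2 of 14 and not at C4 follows from the silyloxy group on C4, and the low temperature should keep 13 from losing MgCl2 and keep both Grignard reagents off the flavone carbonyl.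

Step 8
Reactants: 15 8-{2-[5-(benzyloxy)-4-(tert-butyldimethylsilyloxy)-7-methoxy-2H-chromen-2-yl]-3-chloro-5-methoxyphenyl}-5,7-bis(benzyloxy)-2-[4-(benzyloxy)phenyl]-4H-chromen-4-one
Product: 16 8-{2-[5-(benzyloxy)-7-methoxy-4-oxo-4H-chromen-2-yl]-3-chloro-5-methoxyphenyl}-5,7-bis(benzyloxy)-2-[4-(benzyloxy)phenyl]-4H-chromen-4-one
Conditions: DDQ, CH2Cl2, 0 °C → rt; aq NaHCO3
Reagents that add atoms: none
Why: DDQ oxidation of a silyl enol ether: hydride abstraction from C2–H (allylic, benzylic and next to oxygen) should give a 4-silyloxyflavylium ion that loses the silyl group, driven by formation of the aromatic 4-pyranone.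

Step 9
Reactants: 16 8-{2-[5-(benzyloxy)-7-methoxy-4-oxo-4H-chromen-2-yl]-3-chloro-5-methoxyphenyl}-5,7-bis(benzyloxy)-2-[4-(benzyloxy)phenyl]-4H-chromen-4-one
Product: 17 8-[2-(5-hydroxy-7-methoxy-4-oxo-4H-chromen-2-yl)-5-methoxyphenyl]-5,7-dihydroxy-2-(4-hydroxyphenyl)-4H-chromen-4-one (target)
Conditions: H2 (1 atm), 10% Pd/C, Et3N, THF/MeOH, rt
Reagents that add atoms: none
Why: Palladium-catalysed hydrogenolysis should cleave the four benzyl aryl ethers and the aryl C–Cl bond (Et3N takes up HCl) in one operation, while the methyl ethers and the pyranone C2=C3 bonds are expected to survive at 1 atm and room temperature.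

**Compound list**

1 | apigenin, 5,7-dihydroxy-2-(4-hydroxyphenyl)-4H-chromen-4-one | O=c1cc(-c2ccc(O)cc2)oc2cc(O)cc(O)c12 | starting material
2 | 5,7-bis(benzyloxy)-2-[4-(benzyloxy)phenyl]-4H-chromen-4-one | O=c1cc(-c2ccc(OCc3ccccc3)cc2)oc2cc(OCc3ccccc3)cc(OCc3ccccc3)c12 | intermediate
3 | 5,7-bis(benzyloxy)-2-[4-(benzyloxy)phenyl]-8-iodo-4H-chromen-4-one | O=c1cc(-c2ccc(OCc3ccccc3)cc2)oc2c(I)c(OCc3ccccc3)cc(OCc3ccccc3)c12 | intermediate
4 | 2-chloro-4-methoxyphenol | COc1ccc(O)c(Cl)c1 | starting material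
5 | 2-chloro-6-iodo-4-methoxyphenol | COc1cc(Cl)c(O)c(I)c1 | intermediate
6 | 2-chloro-6-iodo-4-methoxyphenyl trifluoromethanesulfonate | COc1cc(Cl)c(OS(=O)(=O)C(F)(F)F)c(I)c1 | intermediate
7 | 1-(2,6-dihydroxy-4-methoxyphenyl)ethanone | CC(=O)c1c(O)cc(OC)cc1O | starting material
8 | 1-[2-(benzyloxy)-6-hydroxy-4-methoxyphenyl]ethanone | CC(=O)c1c(O)cc(OC)cc1OCc1ccccc1 | intermediate
9 | (E)-1-[2-(benzyloxy)-6-hydroxy-4-methoxyphenyl]-3-(dimethylamino)prop-2-en-1-one | CN(C)/C=C/C(=O)c1c(O)cc(OC)cc1OCc1ccccc1 | intermediate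
10 | 5-(benzyloxy)-7-methoxy-4H-chromen-4-one | COc1cc(OCc2ccccc2)c2c(=O)ccoc2c1 | intermediate
11 | {5,7-bis(benzyloxy)-2-[4-(benzyloxy)phenyl]-4-oxo-4H-chromen-8-yl}magnesium chloride | O=c1cc(-c2ccc(OCc3ccccc3)cc2)oc2c([Mg]Cl)c(OCc3ccccc3)cc(OCc3ccccc3)c12 | intermediate
12 | 3-chloro-5-methoxybenzyne (3-chloro-5-methoxy-1,2-didehydrobenzene) | COC1=CC#CC(Cl)=C1 | intermediate
13 | (2-chloro-6-{5,7-bis(benzyloxy)-2-[4-(benzyloxy)phenyl]-4-oxo-4H-chromen-8-yl}-4-methoxyphenyl)magnesium chloride | COc1cc(Cl)c([Mg]Cl)c(-c2c(OCc3ccccc3)cc(OCc3ccccc3)c3c(=O)cc(-c4ccc(OCc5ccccc5)cc4)oc23)c1 | intermediate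
14 | 5-(benzyloxy)-4-(tert-butyldimethylsilyloxy)-7-methoxychromenylium trifluoromethanesulfonate | COc1cc(OCc2ccccc2)c2c(O[Si](C)(C)C(C)(C)C)cc[o+]c2c1.[O-]S(=O)(=O)C(F)(F)F | intermediate
15 | 8-{2-[5-(benzyloxy)-4-(tert-butyldimethylsilyloxy)-7-methoxy-2H-chromen-2-yl]-3-chloro-5-methoxyphenyl}-5,7-bis(benzyloxy)-2-[4-(benzyloxy)phenyl]-4H-chromen-4-one, racemic at C2 of the 2H-chromene | COc1cc(Cl)c(C2C=C(O[Si](C)(C)C(C)(C)C)c3c(OCc4ccccc4)cc(OC)cc3O2)c(-c2c(OCc3ccccc3)cc(OCc3ccccc3)c3c(=O)cc(-c4ccc(OCc5ccccc5)cc4)oc23)c1 | intermediate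
16 | 8-{2-[5-(benzyloxy)-7-methoxy-4-oxo-4H-chromen-2-yl]-3-chloro-5-methoxyphenyl}-5,7-bis(benzyloxy)-2-[4-(benzyloxy)phenyl]-4H-chromen-4-one | COc1cc(Cl)c(-c2cc(=O)c3c(OCc4ccccc4)cc(OC)cc3o2)c(-c2c(OCc3ccccc3)cc(OCc3ccccc3)c3c(=O)cc(-c4ccc(OCc5ccccc5)cc4)oc23)c1 | intermediate
17 | 8-[2-(5-hydroxy-7-methoxy-4-oxo-4H-chromen-2-yl)-5-methoxyphenyl]-5,7-dihydroxy-2-(4-hydroxyphenyl)-4H-chromen-4-one | COc1ccc(-c2cc(=O)c3c(O)cc(OC)cc3o2)c(-c2c(O)cc(O)c3c(=O)cc(-c4ccc(O)cc4)oc23)c1 | target

**Totals**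

Total step count: 9. Longest linear sequence: 5 steps (steps 1, 2, 7, 8, 9; the branches through steps 3–4 and 5–6 are equally long).

**Steps most likely to fail**

Step 7. The Grignard reagents may attack a flavone carbonyl, 11 may undergo iodine–magnesium exchange with 6 instead of adding to the aryne, or 13 may lose MgCl2 before the hindered carbanion is captured. The fallback sets out from 3 and 8 and comes back to the route at 17. Suzuki–Miyaura coupling of 3 with commercial (2-formyl-5-methoxyphenyl)boronic acid (Pd(OAc)2, SPhos, K3PO4, toluene/water, 90 °C) should give the biaryl aldehyde 2-{5,7-bis(benzyloxy)-2-[4-(benzyloxy)phenyl]-4-oxo-4H-chromen-8-yl}-4-methoxybenzaldehyde F1. Claisen–Schmidt condensation of this aldehyde with acetophenone 8 (KOH, EtOH/THF, rt) should give the 2'-hydroxychalcone (E)-1-[2-(benzyloxy)-6-hydroxy-4-methoxyphenyl]-3-(2-{5,7-bis(benzyloxy)-2-[4-(benzyloxy)phenyl]-4-oxo-4H-chromen-8-yl}-4-methoxyphenyl)prop-2-en-1-one F2. Oxidative cyclisation (I2 cat., DMSO, 120 °C) should give the chlorine-free tetra-O-benzyl biflavone 8-{2-[5-(benzyloxy)-7-methoxy-4-oxo-4H-chromen-2-yl]-5-methoxyphenyl}-5,7-bis(benzyloxy)-2-[4-(benzyloxy)phenyl]-4H-chromen-4-one F3. Hydrogenolysis under the conditions of step 9 without Et3N should then give 17.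

Step 9. The pyranone C2=C3 bonds may be over-reduced during the longer exposure that the C–Cl bond needs, or the C–Cl cleavage may stall once the benzyl groups are gone. The fallback sets out from 16 and comes back at 17, and uses no hydrogen gas. BCl3 with pentamethylbenzene (CH2Cl2, −78 °C) should remove the four benzyl groups and leave the two methyl ethers, giving 8-[3-chloro-2-(5-hydroxy-7-methoxy-4-oxo-4H-chromen-2-yl)-5-methoxyphenyl]-5,7-dihydroxy-2-(4-hydroxyphenyl)-4H-chromen-4-one F4. Homogeneous hydrodechlorination with formate as the hydride source (Pd(OAc)2, XPhos, HCO2Na, DMF, 80 °C) should then give 17.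

Step 8. The silyl enol ether may be desilylated to the flavanone instead of undergoing hydride abstraction, or DDQ may attack the electron-rich benzyl ethers. The fallback sets out from 15 and comes back at 16. Hydrolysis of the silyl enol ether (aq HCl, THF, rt) should give the flavanone 8-{2-[5-(benzyloxy)-7-methoxy-4-oxochroman-2-yl]-3-chloro-5-methoxyphenyl}-5,7-bis(benzyloxy)-2-[4-(benzyloxy)phenyl]-4H-chromen-4-one F5. Dehydrogenation by α-iodination and elimination (I2, pyridine, 90 °C) should then give 16.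

**Further compounds**

F1 | step 7 | 2-{5,7-bis(benzyloxy)-2-[4-(benzyloxy)phenyl]-4-oxo-4H-chromen-8-yl}-4-methoxybenzaldehyde | COc1ccc(C=O)c(-c2c(OCc3ccccc3)cc(OCc3ccccc3)c3c(=O)cc(-c4ccc(OCc5ccccc5)cc4)oc23)c1
F2 | step 7 | (E)-1-[2-(benzyloxy)-6-hydroxy-4-methoxyphenyl]-3-(2-{5,7-bis(benzyloxy)-2-[4-(benzyloxy)phenyl]-4-oxo-4H-chromen-8-yl}-4-methoxyphenyl)prop-2-en-1-one | COc1ccc(/C=C/C(=O)c2c(O)cc(OC)cc2OCc2ccccc2)c(-c2c(OCc3ccccc3)cc(OCc3ccccc3)c3c(=O)cc(-c4ccc(OCc5ccccc5)cc4)oc23)c1
F3 | step 7 | 8-{2-[5-(benzyloxy)-7-methoxy-4-oxo-4H-chromen-2-yl]-5-methoxyphenyl}-5,7-bis(benzyloxy)-2-[4-(benzyloxy)phenyl]-4H-chromen-4-one | COc1ccc(-c2cc(=O)c3c(OCc4ccccc4)cc(OC)cc3o2)c(-c2c(OCc3ccccc3)cc(OCc3ccccc3)c3c(=O)cc(-c4ccc(OCc5ccccc5)cc4)oc23)c1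
F4 | step 9 | 8-[3-chloro-2-(5-hydroxy-7-methoxy-4-oxo-4H-chromen-2-yl)-5-methoxyphenyl]-5,7-dihydroxy-2-(4-hydroxyphenyl)-4H-chromen-4-one | COc1cc(Cl)c(-c2cc(=O)c3c(O)cc(OC)cc3o2)c(-c2c(O)cc(O)c3c(=O)cc(-c4ccc(O)cc4)oc23)c1
F5 | step 8 | 8-{2-[5-(benzyloxy)-7-methoxy-4-oxochroman-2-yl]-3-chloro-5-methoxyphenyl}-5,7-bis(benzyloxy)-2-[4-(benzyloxy)phenyl]-4H-chromen-4-one, racemic | COc1cc(Cl)c(C2CC(=O)c3c(OCc4ccccc4)cc(OC)cc3O2)c(-c2c(OCc3ccccc3)cc(OCc3ccccc3)c3c(=O)cc(-c4ccc(OCc5ccccc5)cc4)oc23)c1
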